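The numbers in the tables are simulated for substances that don't exist.

I decide to compare these flasks by what the chemistry delivered over the run, not by their final yields.

| flask | starting material | coupling partner | time |
|---|---|---|---|
| winter | 120 mM | 96.0 mM |  |
| noon | 120 mM | 190 mM |  |
| spring | 360 mM | 48.0 mM | 5.5 min |

- winter run (time / min: [target] / mM): 0.22: 15.1; 0.35: 20.7; 0.55: 27.6; 0.87: 36.0; 1.4: 43.1; 2.2: 47.6; 3.5: 51.6; 5.5: 53.7
- noon run (time / min: [target] / mM): 0.22: 41.9; 0.35: 54.4; 0.55: 66.9; 0.87: 79.0; 1.4: 88.4; 2.2: 95.6; 3.5: 99.3; 5.5: 101.5

(each reading ± 0.4 mM)

- how the opening rate goes with [coupling partner] round the charge of the winter run: the exponent of the rate at two percent of starting material gone to target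
- target in the spring run at 5.5 min, as a share of the starting material charged

- Overall: starting material + coupling partner -> target.
- Constant volume, constant temperature.
- Readings of a species count what is bound in complexes too.
- "The second partner" is coupling partner.
- An order is taken over about fifteen percent of the charge, up and down.

At 5.5 min the target in the winter run and in the noon run stands short of the charge of the limiting reagent: charge minus target is 42.3 mM of coupling partner in the winter run and 18.5 mM of starting material in the noon run. Yet the winter rate, read from the readings, falls by a factor of 65.4 from the first interval to the last, while the product of the two charges-minus-target falls by a factor of 4.11 from the start to 5.5 min. So in the winter run a coefficient k on that product falls with time.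

I write rate = k·c(starting material)·c(coupling partner), counting both as charge minus target. This integrates in closed form whatever k does: the integral of k over time equals the logarithm of (partner charged × starting material now) / (starting material charged × partner now), divided by the difference of the charges. The winter value is 9.43 M⁻¹, and this reach, the time integral of rate over the product of the two concentrations, is what I carry.

The noon reach is 15.8 M⁻¹, larger by a factor of 1.68 for a partner charge larger by a factor of 1.98. If k keeps one time course, the order in partner across that span reads 1.76. Scaling to the spring charge gives a reach of 5.58 M⁻¹. Inverting the closed form with 5.71 gives 40.5 mM, or 11.3%.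

The forecast, holding that “the active species dies at a clock rate”, gives 1.75 and 10.3%, lower than my figure.

The spring run gives 9.93%, which is 35.8 mM of target, and the exponent round the winter charge is 1.8.

    starting material + coupling partner → target (1.668 M⁻¹ min⁻¹)
    starting material + 2 coupling partner → target + coupling partner (109.2 M⁻² min⁻¹)
    coupling partner → lost reagent (0.3228 min⁻¹)
    starting material + coupling partner ⇌ idle substrate-reagent adduct, settled at all times (1.830 M⁻¹)

Put through the same closed form, the spring run has a reach of 4.04 M⁻¹, smaller than the winter 9.43 M⁻¹.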